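Ring B is a para-hydroquinone, labelled B1 (C–OAr), B2 (CH), B3 (C–OH), B4 (CH), B5 (C–chain), B6 (C–OH); B1, B2, B3 and B6 map onto a 3-aryloxycyclobutenedione and B4, B5 onto a 1-alkylvinyl group, which allows a cyclobutenone ring expansion.
Retrosynthetic cuts, in order: (a) the bond between bridge carbons 11 and 12 counted from ring B (alkene metathesis, then hydrogenation); (b) ring B at B3–B4, with B3–B6 reconnected, back to a 4-alkenyl-4-hydroxy-3-aryloxycyclobutenone; (c) the B6–B5 bond (alkenyllithium plus dione); (d) the B1–O ether bond (phenol plus chlorocyclobutenedione).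
Forward: the ring A phenol and semisquaric chloride give the aryloxy dione, and the C14 alkenyllithium adds to it. Heating builds ring B; acetylation, ring-closing metathesis (21-membered ring), hydrogenation and deprotection follow.
Stereochemistry: the target has no stereocentre. The only one on the route, the cyclobutenone carbinol, is racemic and is destroyed in the ring expansion; the metathesis alkene geometry is erased by hydrogenation.

Key step: step 9

Remark: a 14-carbon bridge requires a dodec-11-enyl arm on ring B and a but-3-enyl arm on ring A (metathesis loses C2H4), so the alkenyl unit added to the dione is tetradeca-1,13-dien-2-yl (C11 Grignard reagent plus the C3 unit of 2,3-dibromopropene).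

Step 1
Reactants: 1 diisopropyl squarate
Product: 3 3-isopropoxycyclobut-3-ene-1,2-dione, via hydroxycyclobutenone 2 (not isolated)
Conditions: LiAlH(Ot-Bu)3, THF, −78 to −20 °C; then 6 M aq. HCl, CH2Cl2, 0 °C to rt
Reagents that add atoms: none
Why: The bulky hydride adds once to a squarate carbonyl (chemoselective 1,2-reduction), and the resulting carbinol ionises in acid and loses isopropanol with carbonyl transposition, which is the standard passage from a squarate diester to the semisquarate ester.

Step 2
Reactants: 3 3-isopropoxycyclobut-3-ene-1,2-dione
Product: 4 3-hydroxycyclobut-3-ene-1,2-dione (semisquaric acid)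
Conditions: 2 M aq. HCl, THF, 60 °C; evaporation
Reagents that add atoms: water, O
Why: Acid-catalysed hydrolysis of the vinylogous ester (water adds at the alkoxy-bearing ring carbon and isopropanol leaves) should give the strongly acidic, water-soluble vinylogous acid, which is recovered by evaporation.

Step 3
Reactants: 4 3-hydroxycyclobut-3-ene-1,2-dione
Product: 5 3-chlorocyclobut-3-ene-1,2-dione (semisquaric chloride)
Conditions: (COCl)2, DMF (cat.), CH2Cl2, 0 °C to rt; volatiles removed, used at once
Reagents that add atoms: oxalyl chloride, ClC(=O)C(=O)Cl
Why: Semisquaric acid behaves as a vinylogous carboxylic acid, so Vilsmeier-type activation with oxalyl chloride and catalytic DMF should turn its enolic hydroxyl into the vinylogous acid chloride (acid chloride formation) with only gaseous by-products.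

Step 4
Reactants: 6 3,5-dimethoxybenzyl bromide
Product: 7 1-(but-3-en-1-yl)-3,5-dimethoxybenzene
Conditions: CH2=CHCH2MgBr, THF/Et2O, 0 °C to rt
Reagents that add atoms: allylmagnesium bromide, C=CC[Mg]Br
Why: The highly nucleophilic allyl Grignard reagent displaces the benzylic bromide directly (Grignard alkylation by nucleophilic substitution), outcompeting homocoupling at low temperature.

Step 5
Reactants: 7 1-(but-3-en-1-yl)-3,5-dimethoxybenzene
Product: 8 3-(but-3-en-1-yl)-5-methoxyphenol
Conditions: NaSEt, DMF, 140 °C; then 1 M aq. HCl
Reagents that add atoms: none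
Why: Thiolate-mediated SN2 O-demethylation of an aryl methyl ether should stop after one methyl group because the phenoxide formed makes loss of a second phenoxide much harder, and the isolated terminal alkene is inert to the thiolate.

Step 6
Reactants: 5 3-chlorocyclobut-3-ene-1,2-dione; 8 3-(but-3-en-1-yl)-5-methoxyphenol
Product: 9 3-[3-(but-3-en-1-yl)-5-methoxyphenoxy]cyclobut-3-ene-1,2-dione
Conditions: i-Pr2NEt, CH2Cl2, −78 to 0 °C; rapid filtration through silica, used at once
Reagents that add atoms: none
Why: The phenol oxygen adds to the chlorine-bearing carbon of the vinylogous acid chloride and chloride is expelled (addition–elimination, the vinylogous counterpart of phenol acylation), so the future hindered diaryl ether C–O bond is made at low temperature without any arene coupling.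

Step 7
Reactants: 10 11-bromo-1-undecene; 11 2,3-dibromopropene
Product: 13 2-bromotetradeca-1,13-diene, via undec-10-en-1-ylmagnesium bromide 12 (not isolated)
Conditions: Mg, THF, 40 °C; then 11, CuI (5 mol%), THF, −20 °C to rt
Reagents that add atoms: none
Why: Grignard formation from the primary bromide followed by copper-catalysed allylic substitution on 2,3-dibromopropene (the vinylic bromide stays inert) is the classical synthesis of 2-bromo-1-alkenes and fixes the chain at fourteen carbons.

Step 8
Reactants: 13 2-bromotetradeca-1,13-diene; 9 3-[3-(but-3-en-1-yl)-5-methoxyphenoxy]cyclobut-3-ene-1,2-dione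
Product: 15 3-[3-(but-3-en-1-yl)-5-methoxyphenoxy]-4-hydroxy-4-(tetradeca-1,13-dien-2-yl)cyclobut-2-en-1-one (racemic), via 2-lithiotetradeca-1,13-diene 14 (not isolated)
Conditions: t-BuLi (2.0 equiv), Et2O, −78 °C; cannulated into 9, THF, −78 °C; aq. NH4Cl at −78 °C; Et3N-deactivated silica
Reagents that add atoms: none
Why: Bromine–lithium exchange gives the 1-alkylvinyllithium, which should undergo 1,2-addition at −78 °C to the ketone-like carbonyl next to the aryloxy-bearing carbon (the other carbonyl is deactivated as a vinylogous ester), as organolithiums do with alkoxycyclobutenediones, and the new carbinol centre is formed racemic and is of no consequence.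

Step 9
Reactants: 15 3-[3-(but-3-en-1-yl)-5-methoxyphenoxy]-4-hydroxy-4-(tetradeca-1,13-dien-2-yl)cyclobut-2-en-1-one
Product: 16 2-[3-(but-3-en-1-yl)-5-methoxyphenoxy]-6-(dodec-11-en-1-yl)benzene-1,4-diol
Conditions: p-xylene (degassed, 0.02 M), 138 °C, Ar; concentrated under Ar
Reagents that add atoms: none
Why: On heating, the cyclobutenone undergoes a thermal conrotatory 4π electrocyclic opening of the C1–C4 bond (the carbons that become B3 and B6), giving a dienylketene in which the ketene carbon is B3 and the 1-alkylvinyl group sits on B6. The ketene carbon then bonds to the terminal methylene of the vinyl group (B4) in a 6π electrocyclisation, and the resulting cyclohexa-2,4-dienone tautomerises irreversibly to the aromatic hydroquinone; this is the Moore rearrangement of 4-alkenyl-4-hydroxycyclobutenones, the closest known reaction type, here in its less common monoaryloxy form. Ring B is therefore closed by a 6π electrocyclic ring closure that forms the single new C–C bond B3–B4 and places the B6 hydroxyl between the aryloxy group and the chain. No stereocentre is formed, and the racemic carbinol centre of 15 becomes an aromatic carbon. The selectivity needed is torquoselectivity in the ring opening: the hydroxyl donor on the quaternary carbon rotates outward and the alkenyl group inward, so only the ketene geometry that can cyclise is produced and the furanone pathway open to the other rotamer is shut off. Degassed, acid-free solvent protects the acid-labile carbinol and the oxidation-prone product.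

Step 10
Reactants: 16 2-[3-(but-3-en-1-yl)-5-methoxyphenoxy]-6-(dodec-11-en-1-yl)benzene-1,4-diol
Product: 17 2-[3-(but-3-en-1-yl)-5-methoxyphenoxy]-6-(dodec-11-en-1-yl)-1,4-phenylene diacetate
Conditions: Ac2O, pyridine, DMAP (cat.), CH2Cl2, 0 °C to rt
Reagents that add atoms: acetic anhydride, CC(=O)OC(C)=O
Why: DMAP-catalysed O-acetylation of both phenolic hydroxyls (nucleophilic acyl substitution) should protect the oxidation-prone hydroquinone as a diacetate that tolerates ruthenium carbenes and hydrogenation.

Step 11
Reactants: 17 2-[3-(but-3-en-1-yl)-5-methoxyphenoxy]-6-(dodec-11-en-1-yl)-1,4-phenylene diacetate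
Product: 18 macrocyclic alkene diacetate (21-membered ring; E/Z mixture)
Conditions: second-generation Grubbs catalyst (H2IMes)(PCy3)Cl2Ru=CHPh (10 mol%), CH2Cl2 (1 mM), 40 °C
Reagents that add atoms: none
Why: Ring-closing olefin metathesis of two unhindered terminal alkenes at high dilution, driven by loss of ethylene, is a well-established way to close large rings, and the E/Z composition does not matter because the alkene is reduced next.

Step 12
Reactants: 18 macrocyclic alkene diacetate
Product: 19 saturated macrocyclic methyl ether diacetate (tetradecamethylene bridge)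
Conditions: H2 (1 atm), 10% Pd/C, EtOAc, rt
Reagents that add atoms: none
Why: Heterogeneous catalytic hydrogenation should saturate the disubstituted ring alkene, while the aryl methyl ether, the diaryl ether and the aryl acetates are untouched at one atmosphere and room temperature.

Step 13
Reactants: 19 saturated macrocyclic methyl ether diacetate
Product: 21 target CNP0393720.0 (2-oxa-1(1,3),3(1,3)-dibenzenacycloheptadecaphane-1^5,3^2,3^5-triol), via macrocyclic phenol diacetate 20 (not isolated)
Conditions: BBr3, CH2Cl2, −78 to 0 °C; then MeOH (degassed), 0 to 40 °C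
Reagents that add atoms: none
Why: BBr3 cleaves the aryl methyl ether by Lewis acid complexation and bromide attack on the methyl group (the diaryl ether is inert), and the methanol quench generates HBr in methanol, which removes both acetates by acid-catalysed transesterification, so all three phenols are freed without exposing the hydroquinone to base and air.

Compound list
1 | diisopropyl squarate (3,4-diisopropoxycyclobut-3-ene-1,2-dione) | CC(C)OC1=C(OC(C)C)C(=O)C1=O | starting material
2 | hydroxycyclobutenone: 4-hydroxy-2,3-diisopropoxycyclobut-2-en-1-one (racemic) | CC(C)OC1=C(OC(C)C)C(O)C1=O | intermediate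
3 | 3-isopropoxycyclobut-3-ene-1,2-dione | CC(C)OC1=CC(=O)C1=O | intermediate
4 | 3-hydroxycyclobut-3-ene-1,2-dione (semisquaric acid) | OC1=CC(=O)C1=O | intermediate
5 | 3-chlorocyclobut-3-ene-1,2-dione (semisquaric chloride) | ClC1=CC(=O)C1=O | intermediate
6 | 3,5-dimethoxybenzyl bromide | COc1cc(CBr)cc(OC)c1 | starting material
7 | 1-(but-3-en-1-yl)-3,5-dimethoxybenzene | C=CCCc1cc(OC)cc(OC)c1 | intermediate
8 | 3-(but-3-en-1-yl)-5-methoxyphenol | C=CCCc1cc(O)cc(OC)c1 | intermediate
9 | 3-[3-(but-3-en-1-yl)-5-methoxyphenoxy]cyclobut-3-ene-1,2-dione | C=CCCc1cc(OC)cc(c1)OC1=CC(=O)C1=O | intermediate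
10 | 11-bromo-1-undecene | C=CCCCCCCCCCBr | starting material
11 | 2,3-dibromopropene | C=C(Br)CBr | starting material
12 | undec-10-en-1-ylmagnesium bromide | C=CCCCCCCCCC[Mg]Br | intermediate
13 | 2-bromotetradeca-1,13-diene | C=C(Br)CCCCCCCCCCC=C | intermediate
14 | 2-lithiotetradeca-1,13-diene | [Li]C(=C)CCCCCCCCCCC=C | intermediate
15 | 3-[3-(but-3-en-1-yl)-5-methoxyphenoxy]-4-hydroxy-4-(tetradeca-1,13-dien-2-yl)cyclobut-2-en-1-one (racemic) | C=CCCc1cc(OC)cc(c1)OC1=CC(=O)C1(O)C(=C)CCCCCCCCCCC=C | intermediate
16 | 2-[3-(but-3-en-1-yl)-5-methoxyphenoxy]-6-(dodec-11-en-1-yl)benzene-1,4-diol | C=CCCc1cc(OC)cc(c1)Oc1cc(O)cc(c1O)CCCCCCCCCCC=C | intermediate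
17 | 2-[3-(but-3-en-1-yl)-5-methoxyphenoxy]-6-(dodec-11-en-1-yl)-1,4-phenylene diacetate | C=CCCc1cc(OC)cc(c1)Oc1cc(OC(C)=O)cc(c1OC(C)=O)CCCCCCCCCCC=C | intermediate
18 | macrocyclic alkene diacetate: 1^5-methoxy-2-oxa-1(1,3),3(1,3)-dibenzenacycloheptadecaphan-14-ene-3^2,3^5-diyl diacetate, E/Z mixture | COc1cc2cc(c1)Oc1cc(OC(C)=O)cc(c1OC(C)=O)CCCCCCCCCCC=CCC2 | intermediate
19 | saturated macrocyclic methyl ether diacetate: 1^5-methoxy-2-oxa-1(1,3),3(1,3)-dibenzenacycloheptadecaphane-3^2,3^5-diyl diacetate | COc1cc2cc(c1)Oc1cc(OC(C)=O)cc(c1OC(C)=O)CCCCCCCCCCCCCC2 | intermediate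
20 | macrocyclic phenol diacetate: 1^5-hydroxy-2-oxa-1(1,3),3(1,3)-dibenzenacycloheptadecaphane-3^2,3^5-diyl diacetate | Oc1cc2cc(c1)Oc1cc(OC(C)=O)cc(c1OC(C)=O)CCCCCCCCCCCCCC2 | intermediate
21 | CNP0393720.0: 2-oxa-1(1,3),3(1,3)-dibenzenacycloheptadecaphane-1^5,3^2,3^5-triol (achiral) | Oc1cc2cc(c1)Oc1cc(O)cc(c1O)CCCCCCCCCCCCCC2 | target

Total step count: 13.
Longest linear sequence: 10 steps (steps 1, 2, 3, 6, 8, 9, 10, 11, 12, 13, from diisopropyl squarate).

Steps most likely to fail

Step 8. The alkenyllithium may attack the aryloxy-bearing carbon and expel the phenoxide (conjugate addition–elimination), or add to the vinylogous-ester carbonyl. The acid-labile adduct may also ionise on work-up and lose the phenol. The fallback changes the class of carbon nucleophile, not the temperature or solvent. It sets out from 13 and 9: the lithium reagent 14 made from 13 would be transmetalated with anhydrous CeCl3 in THF at −78 °C to (tetradeca-1,13-dien-2-yl)cerium dichloride F1. This reagent is non-basic and strongly oxophilic, and its chemistry is confined to direct addition at the most electrophilic carbonyl. Addition of F1 to 9 at −78 °C and a pH 7 buffer quench would bring the route back at 15.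

Step 6. The moisture-sensitive monochloride 5 may hydrolyse or self-condense before O-substitution takes place, or the electron-rich ring of the phenol may attack through carbon instead of oxygen. The fallback sets out from 8 and does not use 5 (steps 1 to 3 are bypassed). Crystalline, commercial squaric acid dichloride (3,4-dichlorocyclobut-3-ene-1,2-dione, ClC1=C(Cl)C(=O)C1=O) would take up one equivalent of 8 (i-Pr2NEt, CH2Cl2, −78 °C) to give 3-[3-(but-3-en-1-yl)-5-methoxyphenoxy]-4-chlorocyclobut-3-ene-1,2-dione F2. The remaining vinylogous acyl chloride would then be reduced with Bu3SnH and catalytic Pd(PPh3)4 in toluene at rt, the vinylogous form of the palladium-catalysed hydrostannane reduction of acid chlorides. The fallback comes back to the route at 9.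

Step 11. Intermolecular metathesis (oligomer formation) may outrun closure of the 21-membered ring, and ruthenium hydride-mediated double-bond migration may lead to ring-contracted homologues. The fallback sets out from 17. Both terminal alkenes would be cleaved (OsO4 cat., NaIO4, 2,6-lutidine, dioxane/H2O) to 2-[3-methoxy-5-(3-oxopropyl)phenoxy]-6-(11-oxoundecyl)-1,4-phenylene diacetate F3. This dialdehyde would be cyclised by intramolecular McMurry coupling (TiCl3(DME)1.5, Zn–Cu couple, DME, reflux, slow addition), a reductive carbonyl coupling on low-valent titanium that favours large rings. The two carbons removed are the same two that metathesis would expel, so the coupling should give the same alkene. Any acetate lost under the reductive conditions would be restored with Ac2O/pyridine, and the fallback comes back to the route at 18.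

Further compounds
F1 | step 8 | (tetradeca-1,13-dien-2-yl)cerium dichloride | Cl[Ce](Cl)C(=C)CCCCCCCCCCC=C
F2 | step 6 | 3-[3-(but-3-en-1-yl)-5-methoxyphenoxy]-4-chlorocyclobut-3-ene-1,2-dione | C=CCCc1cc(OC)cc(c1)OC1=C(Cl)C(=O)C1=O
F3 | step 11 | 2-[3-methoxy-5-(3-oxopropyl)phenoxy]-6-(11-oxoundecyl)-1,4-phenylene diacetate | O=CCCc1cc(OC)cc(c1)Oc1cc(OC(C)=O)cc(c1OC(C)=O)CCCCCCCCCCC=O
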